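I fitted no constants; I divided readings instead, and in logarithms a ratio of charges gives an exponent directly.

| flask | L | Z | E | time |
|---|---|---|---|---|
| birch | 0.600 M | 0.480 M | 0.0300 M |  |
| ash | 0.300 M | 0.180 M | 0.0300 M |  |
| oak | 0.600 M | 0.480 M | 0.0150 M |  |
| larch | 0.600 M | 0.480 M | 0.00460 M | 140 min |

| birch run: time / min | birch run: [L] / M | ash run: time / min | ash run: [L] / M | oak run: time / min | oak run: [L] / M |
|---|---|---|---|---|---|
| 28 | 0.534 | 28 | 0.265 | 28 | 0.565 |
| 56 | 0.473 | 56 | 0.226 | 56 | 0.534 |
| 84 | 0.432 | 84 | 0.208 | 84 | 0.511 |
| 110 | 0.394 | 110 | 0.190 | 110 | 0.495 |
| 140 | 0.357 | 140 | 0.180 | 140 | 0.467 |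

(readings scatter by 0.003 M)

- how the opening rate goes with [E] round the charge of the birch run: the exponent of the rate at two percent of L gone to J
- L in the larch run at 140 min, as a share of the L charged

- Overall: L + Z -> J, with E as catalyst.
- Constant volume, constant temperature.
- Readings of a species count what is bound in complexes too.
- An order is taken over about fifteen percent of the charge, up and down.

The birch and oak runs differ in E, so I tested whether E merely stretches the clock. The first way compared times at equal L: birch reached 0.534 M at 28 min, and oak reached 0.534 M at 56 min.

n = log(time ratio) / log(E ratio) = 1.00

The second way compared the L lost at equal clock, 28 min.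

m = log(loss ratio) / log(E ratio) = 0.915

One standard deviation on the oak loss shifts m by 0.119, and n and m differ by less than that. I therefore trusted an opening exponent near one.

That gave me a quantity to carry. For the larch run at 140 min, the birch-equivalent time τ is 21.5 min: the clock time multiplied by the flask's [E] and divided by the [E] of the birch run. The first birch chord gives a larch loss of 0.0506 M, which leaves 91.6%.

The late readings then parted from this rule. Oak at 140 min has τ = 70.0 min, and birch, halfway between its readings at 56 min and 84 min, stood near 0.453 M. Oak stood higher, at 0.467 M. Its loss was 0.902 of the birch loss at the same τ, so τ was the way that cheated at this late reading. Applying that factor to larch gave me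

L share = 92.4%

I read this as low, because the larch gap between clock and τ is wider than the oak gap.

The forecast gave 1 for the exponent and 92.6% for L, close to my share, on the ground that the fall in rate “points to catalyst decay in time”.

The flask gave 1.1 and 93.1%, so the forecast stands within its margins.

    E + L → EL (2.670 /M/min)
    EL + Z → J + E (0.8760 /M/min)
    EL + L ⇌ EL2, settled at all times (6.680 /M)
    Z → Yx (0.002946 /min)

The step Z → Yx contains no E and has a half-life of 235 min. J reached a quarter of the L charged at 71.1 min in the birch run and at 170 min in the oak run, which is τ = 85.2 min for oak, later than birch. At τ = 21.5 min, the larch run lost 0.0417 M of L against the 0.0506 M from the birch chord, a ratio of 0.823.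

(The numbers in the tables are simulated with made-up constants; noise was put on by code.)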